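## Structural features

Kanzonol L (29) is an achiral isoflavone. Ring A is fused to the pyranone ring C, ring B is bonded through C1' to C3, and a 2,2-dimethyl-2H-pyran (ring D) is fused to ring B through C2' (ring oxygen) and C3' (the vinylic C4''). Ring A is fully substituted, with hydroxyls on C5 and C7 and 3-methylbut-2-enyl chains on C6 and C8. Ring B carries four contiguous substituents (C1'–C3, C2'–O, C3'–C4'', C4'–OH) and hydrogen only on C5' and C6'. There is no stereocentre, so no two stereocentres stand next to each other and nothing has to be set or guarded against epimerisation. The fragile groups are the two prenyl double bonds, each beside a free phenol (acid closes them to chromans), the styrene-like ring D alkene activated by two ortho oxygens, and three phenols, one chelated to the C4 carbonyl. The difficulty is twofold: ring D must sit on the oxygen next to C1' and not on the C4' oxygen, which a resorcinol chromenylation does not deliver cleanly, and the hexasubstituted ring A must be joined to the C4 carbonyl without the Lewis acids that prenyl groups and ring D do not tolerate. The key step exploits the sequence C1'(carbon substituent)–C2'(O)–C3'(C4''): it maps onto C8(ester)–C8a(O1)–C4a(C4) of a 4-oxygenated 2-pyrone already fused to ring D, so only C4' with its oxygen and C5' have to be brought in, as a two-carbon alkyne unit spanning C4a and C7.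

## Logic of the disconnections

29 from 28. Only the O–Si bond on C4' is cut. Carrying the silyl group from the key step to the end spares a protecting-group exchange and keeps this phenol masked through the organolithium and acid steps. The forward step needs buffered fluoride, because 29 has three acidic phenols and a base-sensitive pyranone.

28 from 26 (through 27). The cuts are O1–C2 and C2–C3 of ring C and the three acetal C–O bonds on ring A. C2 is a one-carbon electrophile placed on the benzylic methylene; because ring A of 26 is symmetric, either flanking oxygen closes the same ring. The gain is an open ketone with ring closure and deprotection in one operation. The forward step needs acid that cleaves three acetals and expels the amine but leaves two prenyl groups beside phenols and the ring D alkene alone.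

26 from 25 and 17. The cut is C4–C4a, carbonyl to ring A. This bond is classically made by Friedel–Crafts acylation of a prenylated phloroglucinol, which the prenyl groups and ring D would not survive; cutting it as aryl anion plus amide keeps the chemistry basic. The gain is two fragments of similar size. The forward step requires that 25 add to the carbonyl faster than it deprotonates the benzylic CH2 of 17, and that addition stop at the ketone.

25 from 24, 22, 19 and 18, with 20. The cuts are the two aryl–CH2 bonds of the prenyl groups and three O–CH2 bonds. Every ring A carbon of 19 lies between two acetal oxygens, so three successive directed metalations address the three positions with no regiochemical choice. The gain is a return to 18 and 20. The forward steps require ring lithiation to beat lateral lithiation of the prenyl CH2 and allylation to occur at the primary carbon of 20.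

17 from 16 from 13. One carbon is taken out from between ring B and the carboxyl carbon, and the hydroxamate is exchanged for methoxide. The cycloaddition needs the ester directly on the ring as its activating group, whereas the isoflavone needs aryl–C3–C4. The gain is arrival at 13. The forward homologation must run a carbenoid rearrangement in the presence of the aryl silyl ether and the ring D alkene.

13 from 7 and 11 (key step). The cuts are C3'–C4' and C5'–C6' of ring B, with CO2 restored between C4a and C7. A regioselective arene functionalisation is replaced by a cycloaddition whose orientation follows from polarity, with ring D already fused. The gain is a bicyclic pyrone and a two-carbon alkyne in place of a tetrasubstituted arene. The forward step needs the siloxy carbon on C4a and a temperature at which 11 survives.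

7 from 4 and 5. The cuts are O1–C2 and C4–C4a of ring D, a formal [3+3] annulation. The gain is a monocyclic pyrone and a four-carbon enal. The forward step must close through the C4 oxygen and not the lactone carbonyl, and the amine catalyst must not open the pyrone at C6.

4 from 1 and 2. The cuts are C5–C6 and the lactone O1–C2 bond of the pyrone; C6 comes from 2. The forward step needs condensation at only one of the two equivalent methylene groups of 1.

11 from 8. The cuts are the C–O and O–Si bonds. The forward step needs oxygen transfer to a metalated alkyne and silylation on oxygen, not carbon.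

## Other disconnections considered

Alternative 1: Ring B is cut at C2'–C3', C4'–C5' and C1'–C2' (C5'–C6' comes from the preceding 1,2-shift), so it is built last on a complete, protected ring A/C chromone.
- Forward key step: the α'-diazo enone A1 is irradiated. Wolff rearrangement gives a vinylketene that adds the prenyl-bearing siloxyalkyne A2 in a [2+2] sense; four-electron opening, six-electron closure and tautomerisation would give A3, with a free C2' hydroxyl, the prenyl group on C3' and the silyl ether on C4'. Ring D would then be closed by dehydrogenative cyclisation of the C2' hydroxyl onto the C3' prenyl group.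
- In favour: the C3–C1' bond is inherited from a 3-formylchromone, so no deoxybenzoin, ester homologation or aryllithium–amide coupling is needed; on this point it is better than the chosen plan. Regiocontrol in ring B is mechanistic and equal to that of the chosen plan.
- Against: the key step does not form ring D. The extra oxidation must pick one prenyl group out of three. The photochemical step runs on a chromone that is itself a chromophore and carries three alkenes able to trap a ketene. Diazo transfer needs strong base on a chromone with an electrophilic C2.
- Comparison: the step count is comparable on paper and perhaps slightly shorter, but the riskiest step falls on the most elaborate intermediate, whereas the chosen plan runs its key step on a small bicycle made in two steps.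

Alternative 2: Ring D is cut at C2'–O, C3'–C4'' and O–C2'', so it is added to a ring B that already carries the two-carbon chain.
- Forward key step: CsF releases the strained C2'–C3' triple bond from silyl triflate A4. The carbonyl oxygen of 5 attacks C2', the carbon remote from the C4' acetal oxygen; the aryl anion at C3' closes on the carbonyl carbon, and the four-membered adduct opens and recloses by oxa-6π electrocyclisation to A5.
- In favour: ring D arrives in one step, the orientation is supported by the inductive effect of the C4' oxygen, and the side chain is already at the arylacetaldehyde oxidation level, so no homologation is needed; that is a point on which it is better than the chosen plan.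
- Against: attack must occur at C2', which is flanked by the side chain, so sterics oppose the electronic preference. Ene reaction of the aryne with the allylic hydrogens of 5 competes. A4 is itself a 1,2,3,4-tetrasubstituted benzene whose regiocontrolled preparation takes several steps, which relocates the regiochemical problem the pyrone solves by construction.
- Comparison: both plans end in an oxa-6π closure of ring D and are mechanistically on a par there. The route to A4 is likely longer than the four steps to 13.

Alternative 3: The two aryl–CH2 bonds of the C6 and C8 prenyl groups are cut.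
- Forward key step: heating the bis(1,1-dimethylallyl) ether A6 lets each ether undergo a [3,3] shift to its only free ortho carbon and tautomerise, giving A7; no ring is formed.
- In favour: the symmetry of ring A makes both shifts regiospecific. The prenyl groups arrive after the deoxybenzoin is assembled, so they are absent during acylation; on this point it is better than the chosen plan. It uses the symmetry of ring A as the chosen plan does.
- Against: it does nothing for the ring B/D orientation. The tertiary allyl ethers on hindered, hydrogen-bonded phenols are hard to make and usually need propargyl ethers and semi-hydrogenation. Such ethers ionise easily, and the ortho-prenyl phenol products can cyclise. The deoxybenzoin would still have to be made by acylation with a ring D–containing acid.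
- Comparison: the chosen plan installs both prenyl groups in two directed metalations before coupling and is expected to be shorter.

Key step: step 4

Assumption: unprimed locants C2–C8a refer to the isoflavone core or, where 7, 12 and 13 are discussed, to those bicycles; primed locants are ring B and double-primed locants ring D of 29. Compounds 3, 6 and 27 are expected as double-bond isomer mixtures that converge, and 12 is racemic and transient.

## Route

Step 1
Reactants: 1 dimethyl 3-oxopentanedioate; 2 trimethyl orthoformate
Product: 4 methyl 4-hydroxy-2-oxo-2H-pyran-5-carboxylate, via methoxymethylidene diester 3 (not isolated)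
Conditions: HC(OMe)3, Ac2O, 120 °C; then 2 M HCl, 25 °C
Reagents that add atoms: water, O
Why: Alkoxymethylene condensation at one of the two equivalent active methylene groups gives 3; acid then hydrolyses the vinylogous ester and the formyl enol lactonises onto the remote ester in a six-membered acyl substitution, which should give the 6-unsubstituted 4-hydroxy-2-pyrone.

Step 2
Reactants: 4 methyl 4-hydroxy-2-oxo-2H-pyran-5-carboxylate; 5 3-methylbut-2-enal
Product: 7 methyl 2,2-dimethyl-5-oxo-2H,5H-pyrano[4,3-b]pyran-8-carboxylate, via alkylidene pyrandione 6 (not isolated)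
Conditions: ethylenediammonium diacetate (10 mol %), CH2Cl2, 40 °C
Reagents that add atoms: none
Why: Knoevenagel condensation of the iminium ion of 5 at C3 of 4 gives the 1-oxatriene 6, which closes by oxa-6π electrocyclisation through the C4 oxygen so that the lactone is kept; this formal [3+3] annulation is routine for 4-hydroxy-2-pyrones and enals.

Step 3
Reactants: 8 acetylene
Product: 11 (ethynyloxy)triisopropylsilane, via lithium acetylide 9 (not isolated), via lithium ethynolate 10 (not isolated)
Conditions: n-BuLi, THF, −78 °C; t-BuOOLi (from t-BuOOH, LiN(SiMe3)2), −78 to −20 °C; i-Pr3SiOTf, −78 °C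
Reagents that add atoms: tert-butyl hydroperoxide, CC(C)(C)OO; triisopropylsilyl trifluoromethanesulfonate, CC(C)[Si](C(C)C)(C(C)C)OS(=O)(=O)C(F)(F)F
Why: The acetylide attacks the electrophilic oxygen of the lithium peroxide to give the ynolate 10, and the bulky silyl triflate silylates it on oxygen rather than carbon; oxidation of lithium acetylides followed by O-silylation is the standard entry to triisopropylsilyl ynol ethers.

Step 4
Reactants: 7 methyl 2,2-dimethyl-5-oxo-2H,5H-pyrano[4,3-b]pyran-8-carboxylate; 11 (ethynyloxy)triisopropylsilane
Product: 13 methyl 2,2-dimethyl-5-(triisopropylsilyloxy)-2H-chromene-8-carboxylate, via bridged lactone adduct 12 (not isolated)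
Conditions: PhMe, 100 °C, sealed tube
Reagents that add atoms: none
Why: The pyrone of 7 is a push–pull diene whose C7 terminus is electrophilic (β to the ester and attached to O6) and whose C4a terminus is the nucleophilic β-carbon of the C8a enol ether, while 11 is polarised the opposite way, so an inverse-electron-demand Diels–Alder reaction, concerted but strongly asynchronous, should join the alkyne CH to C7 and the siloxy carbon to C4a. The bridged lactone 12 then loses CO2 by retro-[4+2] cycloreversion driven by aromatisation, which is the known behaviour of 2-pyrones with electron-rich alkynes such as ynamines and alkoxyalkynes. Ring B is closed in a [4+2] mode, with the σ bonds C3'–C4' and C5'–C6' formed across the diene termini, and ring D is carried through untouched and ends angularly fused. No stereocentre remains, because the two bridgeheads of 12 are erased on aromatisation. The step needs regioselectivity (siloxy carbon to C4a, not C7) and chemoselectivity (pyrone diene, not the ring D alkene or a [2+2] addition across C7=C8); the first is secured by the matched polarisation, with both the ester and the lactone carbonyl directing the nucleophilic carbon to C7, and the second by six-membered closure being favoured thermally over four-membered closure and by the electron-rich 2H-pyran diene being mismatched with an electron-rich alkyne. The bulky triisopropylsilyl group should keep the ynol ether from isomerising to a silylketene at this temperature and stays on oxygen in 13.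

Step 5
Reactants: 13 methyl 2,2-dimethyl-5-(triisopropylsilyloxy)-2H-chromene-8-carboxylate
Product: 16 methyl 2-[2,2-dimethyl-5-(triisopropylsilyloxy)-2H-chromen-8-yl]acetate, via dibromo enolate 14 (not isolated), via aryl ynolate 15 (not isolated)
Conditions: CH2Br2, lithium 2,2,6,6-tetramethylpiperidide, THF, −78 °C; LiN(SiMe3)2; n-BuLi, −78 to 25 °C; HCl, MeOH, 0 °C
Reagents that add atoms: dibromomethane, BrCBr; methanol, CO
Why: Kowalski ester homologation: dibromomethyllithium adds to the ester and loss of methoxide gives 14, bromine–lithium exchange generates a carbenoid whose aryl group shifts to the neighbouring carbon to give the ynolate 15, and acidic methanol protonates it to a ketene that is trapped as the methyl ester. The aryl silyl ether and the ring D alkene should be inert to the lithium reagents at low temperature.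

Step 6
Reactants: 16 methyl 2-[2,2-dimethyl-5-(triisopropylsilyloxy)-2H-chromen-8-yl]acetate
Product: 17 2-[2,2-dimethyl-5-(triisopropylsilyloxy)-2H-chromen-8-yl]-N-methoxy-N-methylacetamide
Conditions: MeNHOMe·HCl, i-PrMgCl, THF, −20 to 0 °C
Reagents that add atoms: N,O-dimethylhydroxylamine hydrochloride, CNOC.Cl
Why: The chloromagnesium amide of N,O-dimethylhydroxylamine, formed in the flask, converts the methyl ester into the Weinreb amide by acyl substitution faster than the ester enolises.

Step 7
Reactants: 18 phloroglucinol
Product: 19 1,3,5-tris(methoxymethoxy)benzene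
Conditions: NaH, MeOCH2Cl, DMF, 0 °C
Reagents that add atoms: chloromethyl methyl ether, COCCl
Why: Williamson-type O-alkylation of the phenoxides with the hard chloromethyl ether gives the tris-acetal, which protects ring A and installs three directing groups for lithiation.

Step 8
Reactants: 19 1,3,5-tris(methoxymethoxy)benzene; 20 1-bromo-3-methylbut-2-ene
Product: 22 1,3,5-tris(methoxymethoxy)-2-(3-methylbut-2-enyl)benzene, via aryllithium 21 (not isolated)
Conditions: n-BuLi, THF, 0 °C; CuBr·SMe2 (10 mol %), then 20, −78 to 0 °C
Reagents that add atoms: none
Why: Directed ortho-metalation at a carbon flanked by two acetal oxygens gives 21, and copper-catalysed allylic substitution at the primary carbon of 20 gives the linear prenyl arene.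

Step 9
Reactants: 22 1,3,5-tris(methoxymethoxy)-2-(3-methylbut-2-enyl)benzene; 20 1-bromo-3-methylbut-2-ene
Product: 24 1,3,5-tris(methoxymethoxy)-2,4-bis(3-methylbut-2-enyl)benzene, via aryllithium 23 (not isolated)
Conditions: n-BuLi, THF, 0 °C; CuBr·SMe2 (10 mol %), then 20, −78 to 0 °C
Reagents that add atoms: none
Why: A second directed ortho-metalation at one of the two equivalent remaining positions, each again between two acetal oxygens, and the same allylation install the second prenyl group; ring lithiation should outrun lateral lithiation of the prenyl CH2.

Step 10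
Reactants: 24 1,3,5-tris(methoxymethoxy)-2,4-bis(3-methylbut-2-enyl)benzene; 17 2-[2,2-dimethyl-5-(triisopropylsilyloxy)-2H-chromen-8-yl]-N-methoxy-N-methylacetamide
Product: 26 2-[2,2-dimethyl-5-(triisopropylsilyloxy)-2H-chromen-8-yl]-1-[2,4,6-tris(methoxymethoxy)-3,5-bis(3-methylbut-2-enyl)phenyl]ethanone, via aryllithium 25 (not isolated)
Conditions: n-BuLi, THF, 0 °C; then 17, −78 to 0 °C; aq. NH4Cl
Reagents that add atoms: none
Why: Directed ortho-metalation of the last ring C–H gives 25, whose addition to the Weinreb amide stops at the chelated tetrahedral intermediate, so the Weinreb ketone synthesis should give the deoxybenzoin without over-addition and without any Lewis acid.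

Step 11
Reactants: 26 2-[2,2-dimethyl-5-(triisopropylsilyloxy)-2H-chromen-8-yl]-1-[2,4,6-tris(methoxymethoxy)-3,5-bis(3-methylbut-2-enyl)phenyl]ethanone
Product: 28 3-[2,2-dimethyl-5-(triisopropylsilyloxy)-2H-chromen-8-yl]-5,7-dihydroxy-6,8-bis(3-methylbut-2-enyl)-4H-chromen-4-one, via enaminone 27 (not isolated)
Conditions: Me2NCH(OMe)2, PhMe, 100 °C; evaporate; 3 M HCl, MeOH, 45 °C
Reagents that add atoms: N,N-dimethylformamide dimethyl acetal, COC(OC)N(C)C
Why: Condensation of the formamide acetal at the activated benzylic methylene gives the enaminone 27; methanolic HCl then removes the acetals, and the freed ortho phenol adds to the protonated enaminone and expels dimethylamine (conjugate addition–elimination), with the symmetry of ring A making either ortho oxygen give the same isoflavone. The aryl triisopropylsilyl ether is expected to survive, and any that is lost simply gives 29 early.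

Step 12
Reactants: 28 3-[2,2-dimethyl-5-(triisopropylsilyloxy)-2H-chromen-8-yl]-5,7-dihydroxy-6,8-bis(3-methylbut-2-enyl)-4H-chromen-4-one
Product: 29 kanzonol L, 5,7-dihydroxy-3-(5-hydroxy-2,2-dimethyl-2H-chromen-8-yl)-6,8-bis(3-methylbut-2-enyl)-4H-chromen-4-one
Conditions: Bu4NF, AcOH, THF, 0 °C
Reagents that add atoms: none
Why: Fluoride cleaves the aryl O–Si bond (desilylation); acetic acid buffers the phenoxides so that the pyranone ring and the prenyl groups are not exposed to strong base.

## Compound list

1 | dimethyl 3-oxopentanedioate | COC(=O)CC(=O)CC(=O)OC | starting material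
2 | trimethyl orthoformate | COC(OC)OC | starting material
3 | dimethyl 2-(methoxymethylidene)-3-oxopentanedioate (double-bond geometry not controlled) | COC=C(C(=O)OC)C(=O)CC(=O)OC | intermediate (not isolated)
4 | methyl 4-hydroxy-2-oxo-2H-pyran-5-carboxylate | COC(=O)C1=COC(=O)C=C1O | intermediate
5 | 3-methylbut-2-enal | CC(C)=CC=O | starting material
6 | methyl 3-(3-methylbut-2-enylidene)-2,4-dioxo-3,4-dihydro-2H-pyran-5-carboxylate (double-bond geometry not controlled) | COC(=O)C1=COC(=O)C(=CC=C(C)C)C1=O | intermediate (not isolated)
7 | methyl 2,2-dimethyl-5-oxo-2H,5H-pyrano[4,3-b]pyran-8-carboxylate | CC1(C)C=CC2=C(O1)C(C(=O)OC)=COC2=O | intermediate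
8 | acetylene | C#C | starting material
9 | lithium acetylide | [Li]C#C | intermediate (not isolated)
10 | lithium ethynolate | [Li]OC#C | intermediate (not isolated)
11 | (ethynyloxy)triisopropylsilane | C#CO[Si](C(C)C)(C(C)C)C(C)C | intermediate
12 | bridged lactone from [4+2] addition of 11 across C4a and C7 of 7, with C5(=O)–O6 as the bridge (racemic; bridgehead configuration fixed by the bicycle) | COC(=O)C1=C2OC(C)(C)C=CC23C(=O)OC1C=C3O[Si](C(C)C)(C(C)C)C(C)C | intermediate (not isolated)
13 | methyl 2,2-dimethyl-5-(triisopropylsilyloxy)-2H-chromene-8-carboxylate | COC(=O)c1ccc(O[Si](C(C)C)(C(C)C)C(C)C)c2c1OC(C)(C)C=C2 | intermediate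
14 | lithium 2,2-dibromo-1-[2,2-dimethyl-5-(triisopropylsilyloxy)-2H-chromen-8-yl]ethenolate | [Li]OC(=C(Br)Br)c1ccc(O[Si](C(C)C)(C(C)C)C(C)C)c2c1OC(C)(C)C=C2 | intermediate (not isolated)
15 | lithium 2-[2,2-dimethyl-5-(triisopropylsilyloxy)-2H-chromen-8-yl]ethynolate | [Li]OC#Cc1ccc(O[Si](C(C)C)(C(C)C)C(C)C)c2c1OC(C)(C)C=C2 | intermediate (not isolated)
16 | methyl 2-[2,2-dimethyl-5-(triisopropylsilyloxy)-2H-chromen-8-yl]acetate | COC(=O)Cc1ccc(O[Si](C(C)C)(C(C)C)C(C)C)c2c1OC(C)(C)C=C2 | intermediate
17 | 2-[2,2-dimethyl-5-(triisopropylsilyloxy)-2H-chromen-8-yl]-N-methoxy-N-methylacetamide | CON(C)C(=O)Cc1ccc(O[Si](C(C)C)(C(C)C)C(C)C)c2c1OC(C)(C)C=C2 | intermediate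
18 | phloroglucinol | Oc1cc(O)cc(O)c1 | starting material
19 | 1,3,5-tris(methoxymethoxy)benzene | COCOc1cc(OCOC)cc(OCOC)c1 | intermediate
20 | 1-bromo-3-methylbut-2-ene | CC(C)=CCBr | starting material
21 | 2,4,6-tris(methoxymethoxy)phenyllithium | [Li]c1c(OCOC)cc(OCOC)cc1OCOC | intermediate (not isolated)
22 | 1,3,5-tris(methoxymethoxy)-2-(3-methylbut-2-enyl)benzene | COCOc1cc(OCOC)c(CC=C(C)C)c(OCOC)c1 | intermediate
23 | 2,4,6-tris(methoxymethoxy)-3-(3-methylbut-2-enyl)phenyllithium | [Li]c1c(OCOC)cc(OCOC)c(CC=C(C)C)c1OCOC | intermediate (not isolated)
24 | 1,3,5-tris(methoxymethoxy)-2,4-bis(3-methylbut-2-enyl)benzene | COCOc1cc(OCOC)c(CC=C(C)C)c(OCOC)c1CC=C(C)C | intermediate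
25 | 2,4,6-tris(methoxymethoxy)-3,5-bis(3-methylbut-2-enyl)phenyllithium | [Li]c1c(OCOC)c(CC=C(C)C)c(OCOC)c(CC=C(C)C)c1OCOC | intermediate (not isolated)
26 | 2-[2,2-dimethyl-5-(triisopropylsilyloxy)-2H-chromen-8-yl]-1-[2,4,6-tris(methoxymethoxy)-3,5-bis(3-methylbut-2-enyl)phenyl]ethanone | COCOc1c(CC=C(C)C)c(OCOC)c(CC=C(C)C)c(OCOC)c1C(=O)Cc1ccc(O[Si](C(C)C)(C(C)C)C(C)C)c2c1OC(C)(C)C=C2 | intermediate
27 | 3-(dimethylamino)-2-[2,2-dimethyl-5-(triisopropylsilyloxy)-2H-chromen-8-yl]-1-[2,4,6-tris(methoxymethoxy)-3,5-bis(3-methylbut-2-enyl)phenyl]prop-2-en-1-one (double-bond geometry not controlled) | COCOc1c(CC=C(C)C)c(OCOC)c(CC=C(C)C)c(OCOC)c1C(=O)C(=CN(C)C)c1ccc(O[Si](C(C)C)(C(C)C)C(C)C)c2c1OC(C)(C)C=C2 | intermediate (not isolated)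
28 | 3-[2,2-dimethyl-5-(triisopropylsilyloxy)-2H-chromen-8-yl]-5,7-dihydroxy-6,8-bis(3-methylbut-2-enyl)-4H-chromen-4-one | CC(C)=CCc1c(O)c(CC=C(C)C)c2occ(-c3ccc(O[Si](C(C)C)(C(C)C)C(C)C)c4c3OC(C)(C)C=C4)c(=O)c2c1O | intermediate
29 | kanzonol L, 5,7-dihydroxy-3-(5-hydroxy-2,2-dimethyl-2H-chromen-8-yl)-6,8-bis(3-methylbut-2-enyl)-4H-chromen-4-one | CC(C)=CCc1c(O)c(CC=C(C)C)c2occ(-c3ccc(O)c4c3OC(C)(C)C=C4)c(=O)c2c1O | target

## Step count and risk

Total: 12 steps. Longest linear sequence: 8 steps (steps 1, 2, 4, 5, 6, 10, 11, 12, from 1 to 29). The ring A branch (steps 7–9) and the alkyne branch (step 3) join at steps 10 and 4.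

Step 4 (key step). The most likely failure is thermal loss of 11 (1,3-silyl shift to a silylketene, or oligomerisation) outpacing a cycloaddition that the electron-donating C8a oxygen slows; conjugate addition at C7 without ring closure is the second concern. The fallback sets out from 7 and replaces the alkyne by a ketene acetal. Heating 7 with commercial 1,1-bis(trimethylsilyloxy)ethene should give the same polarity-matched [4+2] addition (or its stepwise Michael–aldol equivalent); loss of CO2 and β-elimination of trimethylsilanol would aromatise the adduct to methyl 2,2-dimethyl-5-(trimethylsilyloxy)-2H-chromene-8-carboxylate F1. Methanolysis (K2CO3, MeOH) would give methyl 5-hydroxy-2,2-dimethyl-2H-chromene-8-carboxylate F2, and silylation with i-Pr3SiCl and imidazole in DMF comes back to the route at 13.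

Step 3. Monolithium acetylide may disproportionate to the insoluble dilithium salt before oxygen transfer is complete, and silylation may go partly to carbon. The fallback does not set out from 8: it starts from commercial 3-phenylisoxazole F3. Deprotonation at C5 with n-BuLi (THF, −78 °C) fragments the ring to benzonitrile and the same ynolate 10, and silylation with i-Pr3SiOTf as in step 3 comes back to the route at 11.

Step 5. Addition of dibromomethyllithium to an electron-rich, ortho-substituted benzoate may be slow, and the carbenoid may be protonated before the aryl shift, so the homologation may stall at the bromoketone stage. The fallback sets out from 13 and is an Arndt–Eistert sequence. Cleavage of the ester with Me3SiOK in THF gives 2,2-dimethyl-5-(triisopropylsilyloxy)-2H-chromene-8-carboxylic acid F4. Oxalyl chloride with catalytic DMF gives 2,2-dimethyl-5-(triisopropylsilyloxy)-2H-chromene-8-carbonyl chloride F5. Me3SiCHN2 gives 2-diazo-1-[2,2-dimethyl-5-(triisopropylsilyloxy)-2H-chromen-8-yl]ethanone F6. Wolff rearrangement with PhCO2Ag and Et3N in MeOH comes back to the route at 16.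

Step 10. Proton transfer from the benzylic CH2 of 17 to the hindered, basic aryllithium (enolisation in place of addition) would return both partners. The fallback sets out from 17 and changes to a less basic nucleophile and a more reactive electrophile. LiAlH4 at −78 °C reduces 17 to 2-[2,2-dimethyl-5-(triisopropylsilyloxy)-2H-chromen-8-yl]acetaldehyde F7. Aryllithium 25 is transmetalated with anhydrous CeCl3 to dichloro[2,4,6-tris(methoxymethoxy)-3,5-bis(3-methylbut-2-enyl)phenyl]cerium F8. Its addition to F7 gives racemic 2-[2,2-dimethyl-5-(triisopropylsilyloxy)-2H-chromen-8-yl]-1-[2,4,6-tris(methoxymethoxy)-3,5-bis(3-methylbut-2-enyl)phenyl]ethanol F9, and Dess–Martin oxidation comes back to the route at 26.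

Step 11. During acetal cleavage the acid may cyclise a prenyl group onto a neighbouring free phenol or add methanol across the ring D alkene. The fallback sets out from 26, separates the two events and closes ring C under base. ZnBr2 and n-PrSH in CH2Cl2 at 0 °C remove the three acetals to give 2-[2,2-dimethyl-5-(triisopropylsilyloxy)-2H-chromen-8-yl]-1-[2,4,6-trihydroxy-3,5-bis(3-methylbut-2-enyl)phenyl]ethanone F10. Ring closure with HC(OEt)3, pyridine and catalytic piperidine at 110 °C comes back to the route at 28.

## Further compounds

F1 | step 4 | methyl 2,2-dimethyl-5-(trimethylsilyloxy)-2H-chromene-8-carboxylate | COC(=O)c1ccc(O[Si](C)(C)C)c2c1OC(C)(C)C=C2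
F2 | step 4 | methyl 5-hydroxy-2,2-dimethyl-2H-chromene-8-carboxylate | COC(=O)c1ccc(O)c2c1OC(C)(C)C=C2
F3 | step 3 | 3-phenylisoxazole | c1ccc(cc1)-c1ccon1
F4 | step 5 | 2,2-dimethyl-5-(triisopropylsilyloxy)-2H-chromene-8-carboxylic acid | OC(=O)c1ccc(O[Si](C(C)C)(C(C)C)C(C)C)c2c1OC(C)(C)C=C2
F5 | step 5 | 2,2-dimethyl-5-(triisopropylsilyloxy)-2H-chromene-8-carbonyl chloride | ClC(=O)c1ccc(O[Si](C(C)C)(C(C)C)C(C)C)c2c1OC(C)(C)C=C2
F6 | step 5 | 2-diazo-1-[2,2-dimethyl-5-(triisopropylsilyloxy)-2H-chromen-8-yl]ethanone | [N-]=[N+]=CC(=O)c1ccc(O[Si](C(C)C)(C(C)C)C(C)C)c2c1OC(C)(C)C=C2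
F7 | step 10 | 2-[2,2-dimethyl-5-(triisopropylsilyloxy)-2H-chromen-8-yl]acetaldehyde | O=CCc1ccc(O[Si](C(C)C)(C(C)C)C(C)C)c2c1OC(C)(C)C=C2
F8 | step 10 | dichloro[2,4,6-tris(methoxymethoxy)-3,5-bis(3-methylbut-2-enyl)phenyl]cerium | COCOc1c(CC=C(C)C)c(OCOC)c(CC=C(C)C)c(OCOC)c1[Ce](Cl)Cl
F9 | step 10 | racemic 2-[2,2-dimethyl-5-(triisopropylsilyloxy)-2H-chromen-8-yl]-1-[2,4,6-tris(methoxymethoxy)-3,5-bis(3-methylbut-2-enyl)phenyl]ethanol | COCOc1c(CC=C(C)C)c(OCOC)c(CC=C(C)C)c(OCOC)c1C(O)Cc1ccc(O[Si](C(C)C)(C(C)C)C(C)C)c2c1OC(C)(C)C=C2
F10 | step 11 | 2-[2,2-dimethyl-5-(triisopropylsilyloxy)-2H-chromen-8-yl]-1-[2,4,6-trihydroxy-3,5-bis(3-methylbut-2-enyl)phenyl]ethanone | CC(C)=CCc1c(O)c(CC=C(C)C)c(O)c(C(=O)Cc2ccc(O[Si](C(C)C)(C(C)C)C(C)C)c3c2OC(C)(C)C=C3)c1O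
A1 | alternative 1 | (E)-1-diazo-4-[5,7-bis(methoxymethoxy)-6,8-bis(3-methylbut-2-enyl)-4-oxochromen-3-yl]but-3-en-2-one | [N-]=[N+]=CC(=O)/C=C/c1coc2c(CC=C(C)C)c(OCOC)c(CC=C(C)C)c(OCOC)c2c1=O
A2 | alternative 1 | 5-methyl-1-(triisopropylsilyloxy)hex-4-en-1-yne | CC(C)=CCC#CO[Si](C(C)C)(C(C)C)C(C)C
A3 | alternative 1 | 3-[2-hydroxy-3-(3-methylbut-2-enyl)-4-(triisopropylsilyloxy)phenyl]-5,7-bis(methoxymethoxy)-6,8-bis(3-methylbut-2-enyl)chromen-4-one | CC(C)=CCc1c(O)c(-c2coc3c(CC=C(C)C)c(OCOC)c(CC=C(C)C)c(OCOC)c3c2=O)ccc1O[Si](C(C)C)(C(C)C)C(C)C
A4 | alternative 2 | 6-(2,2-dimethoxyethyl)-3-(methoxymethoxy)-2-(trimethylsilyl)phenyl trifluoromethanesulfonate | COC(OC)Cc1ccc(OCOC)c([Si](C)(C)C)c1OS(=O)(=O)C(F)(F)F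
A5 | alternative 2 | 8-(2,2-dimethoxyethyl)-5-(methoxymethoxy)-2,2-dimethyl-2H-chromene | COC(OC)Cc1ccc(OCOC)c2c1OC(C)(C)C=C2
A6 | alternative 3 | 1-[4-(methoxymethoxy)-2,6-bis(2-methylbut-3-en-2-yloxy)phenyl]-2-[5-(methoxymethoxy)-2,2-dimethyl-2H-chromen-8-yl]ethanone | C=CC(C)(C)Oc1cc(OCOC)cc(OC(C)(C)C=C)c1C(=O)Cc1ccc(OCOC)c2c1OC(C)(C)C=C2
A7 | alternative 3 | 1-[2,6-dihydroxy-4-(methoxymethoxy)-3,5-bis(3-methylbut-2-enyl)phenyl]-2-[5-(methoxymethoxy)-2,2-dimethyl-2H-chromen-8-yl]ethanone | CC(C)=CCc1c(O)c(C(=O)Cc2ccc(OCOC)c3c2OC(C)(C)C=C3)c(O)c(CC=C(C)C)c1OCOC
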